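Target dies slowly enough to be timed, and that slow loss is what we carry through these flasks.

| flask | substrate | reagent | remark | time |
|---|---|---|---|---|
| Thursday's | 0.050 M | 0.10 M | run made earlier |  |
| Monday's | 0.050 M | 0.050 M | run made earlier |  |
| Sunday's | 0.050 M | 0.20 M | run made earlier |  |
| red | 0.050 M (fed, over 50 min) | 0.100 M | all else is in the flask from the start; the feed brings no volume worth counting | 1.0 h |
| teal | 0.050 M | 0.100 M | everything together at the start | 1.0 h |
| ochre | 0.050 M | 0.100 M (fed, over 50 min) | all else is in the flask from the start; the feed brings no volume worth counting | 1.0 h |
| green | 0.050 M | 0.100 M (in portions, 3, over 50 min) | first portion at the start, last at 50 min | 1.0 h |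

| Thursday's: time / min | Thursday's: target / % | Monday's: time / min | Monday's: target / % | Sunday's: time / min | Sunday's: target / % |
|---|---|---|---|---|---|
| 3.00 | 50.4 | 5.00 | 53.3 | 5.00 | 29.9 |
| 10.0 | 46.5 | 15.0 | 65.9 | 10.0 | 8.2 |
| 15.0 | 36.5 | 30.0 | 67.0 | 15.0 | 1.7 |
| 25.0 | 23.5 | 40.0 | 66.7 | 30.0 | 0 |
| 40.0 | 15.4 | 60.0 | 66.3 | 60.0 | 0 |

(scatter of a reading: 0.3 percentage points)

* the best flask by amount of target, in percent of the substrate charged; "all alike" if 1.5 percentage points covers them all (red / teal / ochre / green / all alike)
* amount of target at the end, in percent of the substrate charged, red
* amount of target at the end, in percent of the substrate charged, teal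
* amount of target at the end, in percent of the substrate charged, ochre
* amount of target at the end, in percent of the substrate charged, green

- the numbers in the tables scatter by 0.3 percentage points (one standard deviation)
- steps that have been proposed: reagent + target -> over-reaction product; intermediate -> target; substrate + reagent -> intermediate

We take the proposed steps as they stand. With reagent charged at twice the substrate, which is then the limiting reagent, each substrate that reacts takes one reagent and each target lost takes one more. So with substrate and intermediate counted as zero, reagent left equals target left, and the reciprocal of the target fraction climbs in a straight line with time. Thursday's readings from 25.0 min to 40.0 min give a slope whose reciprocal reads 6.70 min, the exposure clock, the lifetime of target against reagent standing at the substrate charge.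

But those readings might still be fed by intermediate. Sunday's last fall, from 8.2% to 1.7%, has reagent near 2.00 substrate charges and gives 6.36 min, a rough reading with a scatter of 0.3 percentage points on that last value, yet close enough to keep the clock. Teal repeats Thursday's recipe, so the line carried on to 60 min gives 10.6%.

The clock matters from the crossing where reagent charged passes what substrate can take. Monday's flask, with equal charges, stays flat from 67.0% to 66.3%. Green's last portion comes at 50 min, leaving 10.0 min of exposure. If the earlier portions have reacted in full by then, the balance puts the target still to be had at the last portion at 66.7% of the charge, less any substrate still unreacted. With none unreacted, we reckon green to end at 33.4%. But substrate may remain: Monday's plateau reading implies 16.6% left in that flask, and green has had more reagent charged by then, so we take that as our lower case, giving 28.6%, still more than teal.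

The forecast names green, with red 19%, teal 10.6%, ochre 24% and green 31%, saying of green that after the last portion “then 10 minutes of decay gives about 31%”.

The flasks give red 19.0%, teal 10.6%, ochre 24.6% and green 32.4%, so green is best.

    reagent + target → over-reaction product (k = 0.0490 M⁻¹ s⁻¹)
    intermediate → target (k = 0.0110 s⁻¹)
    substrate + reagent → intermediate (k = 0.180 M⁻¹ s⁻¹)

Just before green's last portion, at 0.833 h, stood target 57.7% and substrate 5.40%, less substrate than the leftover we read from Monday's. Their sum on the exposure clock of 6.70 min gives 32.5% for green. Ochre held target 37.8% at the end of its feed, and the same clock gives 24.2% against its 24.6%.

The readings come from a simulation for an exercise; scatter was added.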